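**Plan**

- Labdane numbering is used: ring A = C1–C5, C10; ring B = C5–C10; chain C11–C16 on C9; C17 on C8; C18 (methyl) and C19 (CH2O, cis to C20) on C4; C20 = methyl on C10. Retrosynthetic cuts, in order: the C19–O acyl bond; C4–C18 and C4–C19 (back to a C4 ketone); C8=C17; the diene (C15, C16 from ethylene on an alkyne); ring B at C5–C6 and C7–C8 (methyl acrylate supplies C6–C7); a C5–C20 cyclopropane bond that the target lacks; C9–C10.
- Forward: ring A comes from 3-ethoxycyclohex-2-enone; the C9–C8 ester arm, carrying C11–C14, is attached at C10; a cyclopropane is laid across C5=C10; ring B is closed in the key step; then C4, C9, C8, the diene and the ester are finished.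
- Enabling feature: C5, the ring-fusion CH of ring A, lies between C4 (carried as a ketone until it becomes the quaternary centre) and the methyl-bearing quaternary C10, whose arm C9 ends at C8, an sp2 carbon of ring B that can start as an ester. C5 (enolate) and C8 (acyl) are four atoms apart, so a two-carbon acceptor closes ring B.
- The C10 methyl is stored as the CH2 of a C5–C10 cyclopropane; its reductive opening releases C20 as methyl and makes C5 the only enolate carbon of the C4 ketone.
- Stereochemistry: C4 carbinol by catalytic asymmetric reduction; C10 by hydroxyl-directed cyclopropanation; C5 by acrylate attack anti to the C9 arm (trans fusion); C9 by equilibration next to the C8 ketone; C4 by methylation of the C19 ester enolate anti to C20.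

Key step: step 6

Assumption: C9 is carried as a mixture of epimers in 6–16 and C7 of 13–15 is an enolisable β-keto ester centre; both are left undefined in the SMILES until step 10 sets C9.

**Route**

Step 1
Reactants: 1 methyl hex-5-ynoate
Product: 3 methyl 6-(trimethylsilyl)hex-5-ynoate, via bis-silyl ketene acetal 2 (not isolated)
Conditions: LiN(i-Pr)2 (2.2 equiv), THF, −78 °C; Me3SiCl (2.5 equiv), −78 °C to rt; 1 M HCl, THF, 0 °C
Reagents that add atoms: chlorotrimethylsilane C[Si](C)(C)Cl
Why: Double lithiation (alkyne C–H and ester α-C–H) and silylation gives the C-silyl alkyne and the O-silyl ketene acetal, and the acidic work-up hydrolyses only the ketene acetal, so the alkyne alone stays protected (silyl protection).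

Step 2
Reactants: 3 methyl 6-(trimethylsilyl)hex-5-ynoate; 4 3-ethoxycyclohex-2-en-1-one
Product: 6 methyl 2-(3-oxocyclohex-1-en-1-yl)-6-(trimethylsilyl)hex-5-ynoate, via lithium alkoxide adduct 5 (not isolated)
Conditions: LiN(i-Pr)2, THF, −78 °C; then 4, −78 to 0 °C; 1 M HCl, rt
Reagents that add atoms: none
Why: Stork–Danheiser sequence: the ester enolate adds to the vinylogous ester carbonyl and acid-promoted loss of ethanol with allylic transposition gives the 3-substituted cyclohexenone, forming C9–C10; C9 is racemic and enolisable, which is harmless because it is set later.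

Step 3
Reactants: 6 enone ester
Product: 7 methyl 2-[(3R)-3-hydroxycyclohex-1-en-1-yl]-6-(trimethylsilyl)hex-5-ynoate
Conditions: (S)-1-methyl-3,3-diphenyltetrahydro-1H,3H-pyrrolo[1,2-c][1,3,2]oxazaborole (10 mol%), catecholborane, toluene, −78 °C
Reagents that add atoms: none
Why: Corey–Bakshi–Shibata reduction: the oxazaborolidine–borane complex delivers hydride 1,2 to one carbonyl face with the alkenyl side as the large group, which should give the (R)-carbinol at C4, the stereocentre from which all others derive.

Step 4
Reactants: 7 allylic alcohol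
Product: 8 methyl 2-[(1S,5R,6S)-5-hydroxybicyclo[4.1.0]heptan-1-yl]-6-(trimethylsilyl)hex-5-ynoate
Conditions: Et2Zn, CH2I2, CH2Cl2, 0 °C
Reagents that add atoms: diiodomethane ICI
Why: Hydroxyl-directed Simmons–Smith (Furukawa) cyclopropanation: the zinc alkoxide delivers CH2 (the future C20) to the alkene face syn to oxygen, which fixes the configuration of the quaternary C10.

Step 5
Reactants: 8 cyclopropyl carbinol
Product: 9 methyl 2-[(1S,6S)-5-oxobicyclo[4.1.0]heptan-1-yl]-6-(trimethylsilyl)hex-5-ynoate
Conditions: Dess–Martin periodinane, NaHCO3, CH2Cl2, rt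
Reagents that add atoms: none
Why: Dess–Martin oxidation of the secondary cyclopropyl carbinol gives the α,β-cyclopropyl ketone under buffered, non-acidic conditions that leave the cyclopropane and the silylalkyne intact.

Step 6
Reactants: 9 cyclopropyl ketone; 10 methyl acrylate
Product: 13 trans-decalin β-keto ester (C4 ketone; C8 ketone; CO2Me on C7; 5S 10R), via lithium enolate 11 (not isolated), via ester enolate 12 (not isolated)
Conditions: Li (2.1 equiv), NH3(l)/THF, t-BuOH (1.0 equiv), −78 °C; isoprene; NH3 evaporated; methyl acrylate (1.3 equiv), THF, −78 to 0 °C; aq. NH4Cl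
Reagents that add atoms: none
Why: Birch-type two-electron reduction of the α,β-cyclopropyl ketone opens the exocyclic C5–C20 bond, the one aligned with the carbonyl π system, so that C20 becomes the C10 methyl (protonated by t-BuOH) and C5 the only enolate carbon; this lithium enolate adds to methyl acrylate (Michael addition, C5–C6) and the C7 ester enolate so formed acylates itself on the C8 ester of the arm (Dieckmann closure, C7–C8) with loss of methoxide. The closest known reaction types are the reductive cleavage of cyclopropyl ketones with trapping of the regiodefined enolate, and Michael–Dieckmann (Michael-initiated ring closure) annulations of enolates with acrylates. Ring B closes in the second bond formation as a 6-exo-trig attack of the C7 enolate on the C8 ester carbonyl. C10 is already fixed by the cyclopropane, and C5 is set in the Michael step, where the acrylate should approach the enolate face anti to the bulky C9 arm on C10, placing C6 trans to C9 and so H5 anti to C20 (trans-decalin); C7 and C9 stay epimeric at this stage. The step needs reduction of the ketone in preference to the ester and the silylalkyne (lithium titrated at −78 °C, one equivalent of t-BuOH so that no amide base remains), cleavage of the exocyclic and not the ring-fusion cyclopropane bond (orbital overlap), and ring closure faster than proton transfer from the ketone α-positions (intramolecular six-membered transition state at low temperature).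

Step 7
Reactants: 13 β-keto ester
Product: 14 C4 enol triflate (C3=C4) of 13
Conditions: KN(SiMe3)2 (2.2 equiv), THF, −78 °C; PhNTf2 (1.1 equiv), −78 °C
Reagents that add atoms: N-phenylbis(trifluoromethanesulfonimide) O=S(=O)(N(c1ccccc1)S(=O)(=O)C(F)(F)F)C(F)(F)F
Why: Enol triflate formation: the first equivalent of base protects the β-keto ester as its enolate, the second removes kinetically a proton from the C3 methylene (not the C5 methine), and the more reactive ketone enolate is O-triflated, which also locks C5 against epimerisation.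

Step 8
Reactants: 14 enol triflate
Product: 15 diester (C19 ester on C4 conjugated with C3=C4; CO2Me on C7; C8 ketone)
Conditions: Pd(OAc)2 (5 mol%), Ph2P(CH2)3PPh2, CO (1 atm), MeOH, Et3N, DMF, 60 °C
Reagents that add atoms: carbon monoxide [C-]#[O+]; methanol CO
Why: Palladium-catalysed methoxycarbonylation of the enol triflate (oxidative addition, CO insertion, methanolysis) installs C19 as the unsaturated ester.

Step 9
Reactants: 15 diester
Product: 16 keto enoate (C8 ketone; C7 now CH2)
Conditions: LiCl, DMSO, H2O, 135 °C
Reagents that add atoms: none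
Why: Krapcho dealkoxycarbonylation removes the C7 helper ester of the β-keto ester, while the enoate ester, which has no β-carbonyl, should not react.

Step 10
Reactants: 16 keto enoate
Product: 17 terminal alkyne keto enoate with C9 set (5S 9S 10R)
Conditions: K2CO3 (cat.), MeOH, rt
Reagents that add atoms: none
Why: Methoxide cleaves the alkynyl C–Si bond and the mild base equilibrates C9 through the C8 enolate to the epimer with the equatorial side chain (H9 anti to C20), expected to be the more stable one on the trans-decalone.

Step 11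
Reactants: 17 terminal alkyne
Product: 18 diene keto enoate
Conditions: ethylene (4 bar), second-generation Grubbs catalyst RuCl2(=CHPh)(PCy3)(H2IMes) (5 mol%), CH2Cl2, 40 °C
Reagents that add atoms: ethylene C=C
Why: Ethylene–alkyne cross enyne metathesis turns the terminal alkyne into the 2-substituted buta-1,3-diene (C15 and C16 from ethylene); it is run on the ketone so that no exocyclic alkene is present to close a ring by enyne metathesis.

Step 12
Reactants: 18 diene ketone
Product: 19 methyl 18-norlabda-3,8(17),13(16),14-tetraen-19-oate skeleton (5S 9R 10S)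
Conditions: Zn, CH2Br2, TiCl4, THF/CH2Cl2, 0 °C to rt
Reagents that add atoms: dibromomethane BrCBr
Why: Lombardo methylenation (a geminal dimetal reagent, not basic) converts the hindered enolisable C8 ketone to the exocyclic methylene without epimerising C9 and without attacking the ester or the diene.

Step 13
Reactants: 19 tetraene ester
Product: 21 methyl (4R,5S,9R,10S)-labda-8(17),13(16),14-trien-19-oate, via lithium ester enolate 20 (not isolated)
Conditions: LiBH(s-Bu)3, THF, −78 °C; MeI, DMPU, −78 to 0 °C
Reagents that add atoms: iodomethane CI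
Why: Reductive alkylation: conjugate hydride addition to the enoate gives the ester enolate, and iodomethane approaches from the face anti to the axial C20 methyl, which should place C18 equatorial and the ester carbon C19 axial (cis to C20).

Step 14
Reactants: 21 quaternary ester
Product: 22 (4R,5S,9R,10S)-labda-8(17),13(16),14-trien-19-ol
Conditions: LiAlH4, THF, 0 °C to reflux
Reagents that add atoms: none
Why: Hydride reduction of the hindered axial ester gives the neopentyl primary alcohol; the isolated alkenes and the diene are inert to LiAlH4.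

Step 15
Reactants: 22 alcohol; 23 (E)-4-acetoxycinnamic acid
Product: 25 target, via O-acetyl ester 24 (not isolated)
Conditions: 23, EDC·HCl, DMAP, CH2Cl2, rt; then pyrrolidine, 0 °C
Reagents that add atoms: none
Why: Carbodiimide (Steglich) esterification of the primary alcohol, then aminolysis of the aryl acetate in the same flask, which is much faster than attack on the hindered cinnamate ester; the E alkene is brought in intact.

**Compound list**

1 | methyl hex-5-ynoate | C#CCCCC(=O)OC | starting material
2 | [1-methoxy-6-(trimethylsilyl)hex-1-en-5-yn-1-yl]oxy(trimethyl)silane (E/Z) | COC(O[Si](C)(C)C)=CCCC#C[Si](C)(C)C | intermediate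
3 | methyl 6-(trimethylsilyl)hex-5-ynoate | C[Si](C)(C)C#CCCCC(=O)OC | intermediate
4 | 3-ethoxycyclohex-2-en-1-one | CCOC1=CC(=O)CCC1 | starting material
5 | lithium 3-ethoxy-1-[1-methoxy-1-oxo-6-(trimethylsilyl)hex-5-yn-2-yl]cyclohex-2-en-1-olate | C[Si](C)(C)C#CCCC(C(=O)OC)C1([O-])C=C(OCC)CCC1.[Li+] | intermediate
6 | methyl 2-(3-oxocyclohex-1-en-1-yl)-6-(trimethylsilyl)hex-5-ynoate (racemic at C9) | C[Si](C)(C)C#CCCC(C(=O)OC)C1=CC(=O)CCC1 | intermediate
7 | methyl 2-[(3R)-3-hydroxycyclohex-1-en-1-yl]-6-(trimethylsilyl)hex-5-ynoate (C9 epimers) | C[Si](C)(C)C#CCCC(C(=O)OC)C1=C[C@H](O)CCC1 | intermediate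
8 | methyl 2-[(1S,5R,6S)-5-hydroxybicyclo[4.1.0]heptan-1-yl]-6-(trimethylsilyl)hex-5-ynoate (OH cis to the cyclopropane CH2; C9 epimers) | C[Si](C)(C)C#CCCC(C(=O)OC)[C@@]12C[C@@H]1[C@H](O)CCC2 | intermediate
9 | methyl 2-[(1S,6S)-5-oxobicyclo[4.1.0]heptan-1-yl]-6-(trimethylsilyl)hex-5-ynoate (C9 epimers) | C[Si](C)(C)C#CCCC(C(=O)OC)[C@@]12C[C@@H]1C(=O)CCC2 | intermediate
10 | methyl acrylate | C=CC(=O)OC | starting material
11 | lithium enolate (O on C4, C4=C5) of methyl 2-[(1R)-1-methyl-3-oxocyclohexyl]-6-(trimethylsilyl)hex-5-ynoate | C[Si](C)(C)C#CCCC(C(=O)OC)[C@]1(C)CCCC([O-])=C1.[Li+] | intermediate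
12 | lithium enolate of the C7 ester in methyl 2-[(1R,2S)-2-(3-methoxy-3-oxopropyl)-1-methyl-3-oxocyclohexyl]-6-(trimethylsilyl)hex-5-ynoate | C[Si](C)(C)C#CCCC(C(=O)OC)[C@]1(C)CCCC(=O)[C@H]1CC=C([O-])OC.[Li+] | intermediate
13 | trans-decalin β-keto ester: C4 ketone, C8 ketone, CO2Me on C7, 4-(trimethylsilyl)but-3-ynyl on C9, methyl on C10 (5S,10R; C7 and C9 epimers) | C[Si](C)(C)C#CCCC1C(=O)C(C(=O)OC)C[C@@H]2C(=O)CCC[C@@]12C | intermediate
14 | enol triflate of 13: C4 trifluoromethanesulfonyloxy, C3=C4 (5S,10R; C7 and C9 epimers) | C[Si](C)(C)C#CCCC1C(=O)C(C(=O)OC)C[C@@H]2C(OS(=O)(=O)C(F)(F)F)=CCC[C@@]12C | intermediate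
15 | diester: C4 CO2Me (C19) on C3=C4, CO2Me on C7, C8 ketone (5S,10R; C7 and C9 epimers) | C[Si](C)(C)C#CCCC1C(=O)C(C(=O)OC)C[C@@H]2C(C(=O)OC)=CCC[C@@]12C | intermediate
16 | keto enoate: C8 ketone, C19 ester on C3=C4, silylbutynyl on C9 (5S,10R; C9 epimers) | C[Si](C)(C)C#CCCC1C(=O)CC[C@@H]2C(C(=O)OC)=CCC[C@@]12C | intermediate
17 | keto enoate with but-3-ynyl on C9 (5S,9S,10R) | C#CCC[C@@H]1C(=O)CC[C@@H]2C(C(=O)OC)=CCC[C@@]12C | intermediate
18 | keto enoate with 3-methylidenepent-4-enyl on C9 (5S,9S,10R) | C=CC(=C)CC[C@@H]1C(=O)CC[C@@H]2C(C(=O)OC)=CCC[C@@]12C | intermediate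
19 | methyl 18-norlabda-3,8(17),13(16),14-tetraen-19-oate (5S,9R,10S) | C=CC(=C)CC[C@@H]1C(=C)CC[C@@H]2C(C(=O)OC)=CCC[C@@]12C | intermediate
20 | lithium ester enolate (C4=C19) from conjugate reduction of 19 | C=CC(=C)CC[C@@H]1C(=C)CC[C@@H]2C(=C([O-])OC)CCC[C@@]12C.[Li+] | intermediate
21 | methyl (4R,5S,9R,10S)-labda-8(17),13(16),14-trien-19-oate | C=CC(=C)CC[C@@H]1C(=C)CC[C@@H]2[C@](C)(C(=O)OC)CCC[C@@]12C | intermediate
22 | [(1R,4aS,5R,8aS)-1,4a-dimethyl-6-methylidene-5-(3-methylidenepent-4-en-1-yl)decahydronaphthalen-1-yl]methanol | C=CC(=C)CC[C@@H]1C(=C)CC[C@@H]2[C@](C)(CO)CCC[C@@]12C | intermediate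
23 | (2E)-3-(4-acetoxyphenyl)prop-2-enoic acid | CC(=O)Oc1ccc(/C=C/C(=O)O)cc1 | starting material
24 | O-acetyl derivative of the target (4-acetoxycinnamate of 22) | C=CC(=C)CC[C@@H]1C(=C)CC[C@@H]2[C@](C)(COC(=O)/C=C/c3ccc(OC(C)=O)cc3)CCC[C@@]12C | intermediate
25 | [(1R,4aS,5R,8aS)-1,4a-dimethyl-6-methylidene-5-(3-methylidenepent-4-en-1-yl)decahydronaphthalen-1-yl]methyl (2E)-3-(4-hydroxyphenyl)prop-2-enoate | C=CC(=C)CC[C@@H]1C(=C)CC[C@@H]2[C@](C)(COC(=O)/C=C/c3ccc(O)cc3)CCC[C@@]12C | target

**Count**

Total steps: 15. Longest linear sequence: 15 steps (1 to 25); 4, 10, ethylene and 23 enter as bought reagents.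

**Steps most likely to fail**

Step 6. The dissolved metal may over-reduce the silylalkyne or the ester. Proton transfer to the ester enolate may precede acylation, which would let the ketone side close a Michael–Claisen ring instead. The conjugate addition may be incompletely anti selective. In the fallback the two bond formations are separated and the ketone is taken out of play before ring closure. It sets out from 9. The reductive opening is quenched with Me3SiCl/Et3N to give the regiodefined silyl enol ether methyl 2-[(1R)-1-methyl-3-(trimethylsilyloxy)cyclohex-2-en-1-yl]-6-(trimethylsilyl)hex-5-ynoate F1. A Mukaiyama–Michael addition of F1 to methyl acrylate (TiCl4, CH2Cl2, −78 °C) should give the keto diester methyl 2-[(1R,2S)-2-(3-methoxy-3-oxopropyl)-1-methyl-3-oxocyclohexyl]-6-(trimethylsilyl)hex-5-ynoate F2, whose C5 centre can be equilibrated with DBU to the isomer with the propanoate chain anti to the arm. Kinetic triflation (KN(SiMe3)2, PhNTf2, −78 °C) should give the enol triflate diester methyl 2-[(1R,2S)-2-(3-methoxy-3-oxopropyl)-1-methyl-3-(trifluoromethanesulfonyloxy)cyclohex-3-en-1-yl]-6-(trimethylsilyl)hex-5-ynoate F3, in which the ketone can no longer enolise. A Dieckmann closure with LiN(SiMe3)2 (C7 enolate onto the C8 ester) then gives 14, where the route is rejoined.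

Step 10. The equilibrium at C9 may not lie far enough on the side of the equatorial side chain, because the neighbouring quaternary C10 lowers the usual preference. In the fallback C9 is set by kinetic protonation instead of equilibration. It sets out from 14. NaH and then LiN(i-Pr)2 give the dianion of the β-keto ester, in which C7 is blocked by the ester so that only C9 is deprotonated. Protonation at −78 °C with 2,6-di-tert-butyl-4-methylphenol from the face anti to C20 should give the C9-defined enol triflate (5S,9S,10R) F4. Methoxycarbonylation as in step 8 gives the C9-defined diester F5. Krapcho dealkoxycarbonylation as in step 9, with a short reaction time, gives the C9-defined silylalkyne keto enoate F6. Desilylation under buffered, non-epimerising conditions (Bu4NF, AcOH, THF) gives 17, where the route is rejoined.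

Step 13. The hindered borohydride may reduce the ester 1,2 or give incomplete conjugate reduction, and the one-pot alkylation may suffer O-methylation or poor facial selectivity. In the fallback reduction and alkylation are separated. It sets out from 19. Electron-transfer conjugate reduction (Mg, MeOH) gives the saturated ester methyl 18-norlabda-8(17),13(16),14-trien-19-oate F7 as C4 epimers. Deprotonation with LiN(i-Pr)2 and methylation with MeI (THF, DMPU, −78 °C), again anti to C20, gives 21, where the route is rejoined.

Further compounds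
F1 | step 6 | methyl 2-[(1R)-1-methyl-3-(trimethylsilyloxy)cyclohex-2-en-1-yl]-6-(trimethylsilyl)hex-5-ynoate | C[Si](C)(C)C#CCCC(C(=O)OC)[C@]1(C)CCCC(O[Si](C)(C)C)=C1
F2 | step 6 | methyl 2-[(1R,2S)-2-(3-methoxy-3-oxopropyl)-1-methyl-3-oxocyclohexyl]-6-(trimethylsilyl)hex-5-ynoate | C[Si](C)(C)C#CCCC(C(=O)OC)[C@]1(C)CCCC(=O)[C@H]1CCC(=O)OC
F3 | step 6 | methyl 2-[(1R,2S)-2-(3-methoxy-3-oxopropyl)-1-methyl-3-(trifluoromethanesulfonyloxy)cyclohex-3-en-1-yl]-6-(trimethylsilyl)hex-5-ynoate | C[Si](C)(C)C#CCCC(C(=O)OC)[C@]1(C)CCC=C(OS(=O)(=O)C(F)(F)F)[C@H]1CCC(=O)OC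
F4 | step 10 | enol triflate 14 with C9 defined (5S,9S,10R) | C[Si](C)(C)C#CCC[C@@H]1C(=O)C(C(=O)OC)C[C@@H]2C(OS(=O)(=O)C(F)(F)F)=CCC[C@@]12C
F5 | step 10 | diester 15 with C9 defined (5S,9S,10R) | C[Si](C)(C)C#CCC[C@@H]1C(=O)C(C(=O)OC)C[C@@H]2C(C(=O)OC)=CCC[C@@]12C
F6 | step 10 | keto enoate 16 with C9 defined (5S,9S,10R) | C[Si](C)(C)C#CCC[C@@H]1C(=O)CC[C@@H]2C(C(=O)OC)=CCC[C@@]12C
F7 | step 13 | methyl 18-norlabda-8(17),13(16),14-trien-19-oate (5R,9R,10R; C4 epimers) | C=CC(=C)CC[C@@H]1C(=C)CC[C@@H]2C(C(=O)OC)CCC[C@@]12C
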